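## Structural features

- The target is a trans-fused bicyclo[5.3.0]decene (daucane skeleton). Ring A is a cycloheptene (C1, C2, C3, C4, C5, C6, C10), ring B a cyclopentane (C6, C7, C8, C9, C10), and they share the C6–C10 bond with the C6 methyl and H-10 on opposite faces.
- There are five stereocentres, (1S,5S,6S,9R,10S) in these locants. Four are contiguous along C5–C6–C10–C9, and C1 hangs on C10.
- C6 is quaternary (methyl). C9 is a tertiary carbinol bearing isopropyl, with its oxygen cis to the C6 methyl. C1 carries a 4-methoxybenzoate (O cis to H-10) and C5 an allylic acetate (O cis to the C6 methyl), on either side of the C3-methyl C3=C4 alkene.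
- Fragile points: the allylic C5 acetate (ionisation, SN2′), two different esters that must not exchange or migrate, the tertiary C9 alcohol (dehydration), and C10, which can epimerise whenever C1 is a carbonyl.
- The real difficulty is the quaternary C6 between three stereocentres, the trans ring fusion, and the distinction of the C1 and C5 oxygens.
- The key step exploits the sequence O–C1–C2–C3(CH3)=C4–C5–O of ring A. At the C5 ketone level this is a δ-hydroxy-β-methyl enone, the product of a vinylogous aldol between a C1 aldehyde on C10 and the γ-carbon (C2) of the dienol ether of a 3-methylbut-2-enoyl ketone on C6.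
- Ring A can only close if C3 and C6 are cis across the C4=C5 enol bond (E). That is the isomer in which the quaternary C6 clashes with C3, so enolisation alone will not deliver it.

## Logic of the disconnections

**23 ⇒ 22.** The O–Si bond at C9 is cut last. The tertiary alcohol stays masked because, free, it would quench the Lewis acid of the ring closure and invite dehydration. The forward step must remove silicon without touching two esters, one of them allylic.

**22 ⇒ 21 ⇒ 20.** The acetyl C–O bond and then the C5–H bond are cut, returning C5 to the ketone that the ring closure produces. With the C1 ester already in place, the two ring-A oxygens never compete. The forward reduction must be 1,2-selective and deliver hydride opposite the axial C6 methyl.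

**20 ⇒ 18 + 19.** The acyl C–O bond at C1 is cut. In 18 the C1 hydroxyl is the only free one. The acylation must be mild enough to avoid vinylogous retro-aldol or elimination of the δ-hydroxy enone.

**18 ⇒ 17.** The C1–C2 bond is cut. This removes ring A, the C1 stereocentre and the enone in one stroke and leaves a cyclopentane with three stereocentres. The forward step needs attack through C2 rather than C4, the E dienol ether, face selectivity at C1, and a C10 that does not epimerise.

**17 ⇒ 16 ⇒ 15.** The C1 oxidation level and the C1–O acyl bond are adjusted. The aldehyde must be made last, because an enolisable aldehyde cannot survive the conditions that form a dienol ether. Ester removal and oxidation must therefore be non-acidic and fluoride-free.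

**15 ⇒ 14 ⇒ 12.** The C4=C5 geometry and two O–Si bonds are traced back to enone 12. Enolisation of 12 should place C3 away from C6 (Z), so a separate contra-thermodynamic Z-to-E isomerisation is required.

**12 ⇒ 9.** The C3=C4 π bond (retro-elimination) and the C5=O bond (retro-ozonolysis) lead to the 1,1-disubstituted alkene of 9. An alkenyl group can be added enantioselectively to a β-substituted enone; an acyl anion equivalent cannot. The alkene in 9 must be the only one at that stage.

**9 ⇒ 8 ⇒ 6 + 7.** The C1 O-acyl bond and the C9–isopropyl bond are cut. The forward addition to a hindered ketone must come from the face opposite the C10 substituent and must beat enolisation and reduction.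

**6 ⇒ 3 + 2 (through 4 and 5) and a one-carbon electrophile.** The C6–C5 and C10–C1 bonds are cut, giving two small fragments. The forward step needs catalyst control of the C6 face and capture of the enolate at C10 anti to the bulkier C6 substituent, which is why a branched alkenyl group is chosen.

**2 ⇒ 1.** The O–Si bond is cut; the silyl ether later serves as the leaving group that unveils the enone.

## Other disconnections considered

**Alternative 1:** The cut removes the C6 methyl and the C10–C1 bond together. Forward, a methyl group is transferred from aluminium to the enone acetal A2 under copper/phosphoramidite catalysis, and the aluminium enolate is captured at C10 by the iodo aldehyde A3 to give aldol A1.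
- In its favour: methyl transfer to a 3-substituted cyclopentenone is better precedented than the alkenyl transfer of step 2. The acetal on C6 is bulkier than the alkenyl group of 5, so anti capture at C10 is more secure. Ring A would later close from the vinyl iodide onto a C5 aldehyde, with no dienol ether geometry to control. On these three points the alternative is the better plan.
- Against it here: the C1 carbinol would come from an open-chain aldol transition state, less predictable than the ring-constrained closure of step 10. A3 is a β,γ-unsaturated aldehyde prone to enolisation and conjugation. The later isopropyl addition at C9 would have to tolerate a vinyl iodide that exchanges with Grignard reagents. The C5 carbinol would come from a chromium-mediated closure of open facial selectivity, whereas here C5 is set by reduction of a rigid enone.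
- Comparison: both plans form the C1 bond by carbonyl addition. Step economy is about equal, since the C2–C4 chain, the C5 oxidation level and the ring closure still cost steps after A1.

**Alternative 2:** The cut is the C6–C10 bond, made by ring contraction. Forward, photolysis of the diazo ketone A5 (from a chiral-pool p-menthenone after reduction, alkylation at C6 and diazo transfer) shifts C6 from the carbonyl carbon to C10, and the alcohol solvent traps the ketene as ester A4.
- In its favour: the absolute configuration comes from the chiral pool without asymmetric catalysis, which is safer than step 2 for enantiopurity. The migrating quaternary carbon keeps its configuration. The C10 ester can be equilibrated to the trans isomer, a thermodynamic control that step 2 lacks. On these points it is the equal or the better.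
- Against: A4 has C9 as a CH bearing isopropenyl, so the tertiary carbinol needs a C–H to C–O change at a fully substituted centre with facial control. C6 would be set by alkylation with only remote induction. Diazo transfer next to a quaternary carbon needs prior activation. Ring A is not addressed at all and would still need a closure like step 10.
- Comparison: clearly longer than the chosen plan; as photochemistry it is on a par with step 7.

**Alternative 3:** Two bonds of ring A, C2–C3 and C4–C5, are cut. Forward, the enol of dione A7 adds photochemically to propa-1,2-diene A8, and the methylenecyclobutanol opens by retro-aldol to the seven-membered methylene dione A6.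
- In its favour: ring A with both oxygens arrives in one operation with two C–C bonds formed, a better bond economy than step 10. Both enols of A7 converge on the same A6.
- Against: in A6 the C1 and C5 carbonyls flank an exocyclic methylene almost symmetrically. Moving the alkene toward C4 only, reducing the two ketones to different carbinols and acylating them differently all lack a handle. By contrast, 18 would leave step 10 with C1 as an alcohol, C5 as a ketone and the alkene in place. Ring B must then close by aldol of C10 onto the unmasked C9 ketone although C2 and C4 are more acidic. The orientation of A8 decides whether the methylene ends at C3. The quaternary C6 of A7 still needs an enantioselective synthesis.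
- Comparison: the route to A6 is short, but the differentiation problems afterwards make the whole less predictable than the chosen plan.

Key step: step 10

**Remarks on the chemistry (assumptions).**
- Assumption: the antipode of the chiral carbene ligand in step 2 is the one that gives (S)-C6; the other antipode would give the enantiomeric series.
- Triethylsilyl is used for both silyl groups of 17 and 18; their connectivity and configuration are those the ring closure requires.
- Enolisation of 12 is expected to give the Z dienol ether (C3 anti to C6). The E isomer needed for ring closure is therefore made by a separate isomerisation (step 7).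
- Locants C1–C10 are those of the target throughout. The C10 descriptor changes from S to R in 17 only because C1 becomes an aldehyde; the geometry is unchanged.

## Steps

Step 1
Reactants: 1 2-methylpent-4-yn-2-ol
Product: 2 triethyl[(2-methylpent-4-yn-2-yl)oxy]silane
Conditions: Et3SiOTf, 2,6-lutidine, CH2Cl2, 0 °C
Reagents that add atoms: triethylsilyl trifluoromethanesulfonate, CC[Si](CC)(CC)OS(=O)(=O)C(F)(F)F
Why: O-Silylation of a tertiary alcohol with a silyl triflate; the ether masks the acidic OH during hydroalumination and later becomes the leaving group that unveils the enone.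

Step 2
Reactants: 2 triethyl[(2-methylpent-4-yn-2-yl)oxy]silane; 3 3-methylcyclopent-2-en-1-one
Product: 6 (2S,3S)-2-(hydroxymethyl)-3-methyl-3-[4-methyl-4-(triethylsilyloxy)pent-1-en-2-yl]cyclopentan-1-one (6S,10S; hydroxymethyl trans to the alkenyl group), via alkenylalane 4 (not isolated), via aluminium enolate 5 (not isolated)
Conditions: iBu2AlH, Ni(dppp)Cl2 (3 mol %), THF, 0 °C to rt; then 3, Cu(OTf)2 (5 mol %), chiral sulfonate-bearing imidazolinium salt (NHC precursor, 5.5 mol %), −30 °C; then CH2O (gas), −78 °C; aq. potassium sodium tartrate
Reagents that add atoms: formaldehyde, C=O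
Why: Nickel-catalysed α-selective hydroalumination of the terminal alkyne gives the internal alkenylalane 4, and copper-catalysed asymmetric conjugate addition to the β-substituted enone should set the quaternary C6 (S) under catalyst control. The regiodefined aluminium enolate 5 is captured in a tandem aldol addition with formaldehyde anti to the branched alkenyl group, the bulkier substituent on C6, which sets C10 trans.

Step 3
Reactants: 6 (2S,3S)-2-(hydroxymethyl)-3-methyl-3-[4-methyl-4-(triethylsilyloxy)pent-1-en-2-yl]cyclopentan-1-one; 7 isopropylmagnesium chloride
Product: 8 (1R,2S,3S)-2-(hydroxymethyl)-3-methyl-3-[4-methyl-4-(triethylsilyloxy)pent-1-en-2-yl]-1-(propan-2-yl)cyclopentan-1-ol (6S,9R,10S; C9–OH cis to the hydroxymethyl group)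
Conditions: iPrMgCl (3.5 equiv), CeCl3 (anhydrous, 3.5 equiv), THF, −78 to 0 °C; aq. NH4Cl
Reagents that add atoms: none
Why: Organocerium addition to a ketone, which suppresses enolisation and β-hydride reduction by the branched Grignard reagent. The nucleophile should enter anti to the C10 substituent (held as its chelated alkoxide), on the face of H-10, setting C9 (R) with the oxygen cis to C1.

Step 4
Reactants: 8 (1R,2S,3S)-2-(hydroxymethyl)-3-methyl-3-[4-methyl-4-(triethylsilyloxy)pent-1-en-2-yl]-1-(propan-2-yl)cyclopentan-1-ol
Product: 9 primary pivalate of 8 (C1–O-pivaloyl; 6S,9R,10S)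
Conditions: PivCl, pyridine, CH2Cl2, 0 °C
Reagents that add atoms: pivaloyl chloride, CC(C)(C)C(=O)Cl
Why: Selective acylation of the primary alcohol; the hindered tertiary C9–OH is inert, and the pivalate survives ozonolysis, silyl triflate and light and is later removed by hydride.

Step 5
Reactants: 9 primary pivalate of 8
Product: 12 enone: pivalate of the cyclopentane carrying a 3-methylbut-2-enoyl group on C6, hydroxymethyl on C10 and the free tertiary C9 carbinol (6S,9R,10S), via ozonide 10 (not isolated), via silyloxy ketone 11 (not isolated)
Conditions: O3, CH2Cl2, −78 °C; PPh3, −78 °C to rt; then DBU, rt to 40 °C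
Reagents that add atoms: ozone, [O-][O+]=O
Why: Ozonolysis of the only alkene turns C5 into the ketone, and base-mediated E1cB loss of triethylsilanolate from the β-silyloxy ketone 11 gives the conjugated 3-methylbut-2-enoyl ketone. No stereocentre is touched.

Step 6
Reactants: 12 enone (6S,9R,10S)
Product: 14 (Z)-dienol ether: C6 bears a (1Z)-3-methyl-1-(triethylsilyloxy)buta-1,3-dien-1-yl group (O cis to C3), C9 a triethylsilyloxy group, C10 the pivaloyloxymethyl group, via monosilyl enone 13 (not isolated)
Conditions: Et3SiOTf (3 equiv), Et3N (5 equiv), CH2Cl2, −78 °C to rt
Reagents that add atoms: triethylsilyl trifluoromethanesulfonate, CC[Si](CC)(CC)OS(=O)(=O)C(F)(F)F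
Why: The silyl triflate silylates the tertiary alcohol and soft-enolises the enone through a γ-methyl group (vinylogous enolisation; C6 has no α-hydrogen). The Z isomer is expected because C3 avoids the quaternary C6 (allylic 1,3-strain).

Step 7
Reactants: 14 (Z)-dienol ether
Product: 15 (E)-dienol ether: as 14 but with C3 and C6 cis across C4=C5 (O trans to C3)
Conditions: fac-Ir(ppy)3 (1 mol %), 450 nm LEDs, degassed THF (0.02 M), rt
Reagents that add atoms: none
Why: Triplet-sensitised E/Z isomerisation of a conjugated diene. The near-planar Z diene accepts triplet energy and twists about C4=C5, whereas the E isomer is forced out of conjugation by the C6/C3 clash, has the higher triplet energy and is not re-excited, so it should accumulate, as hindered cis dienes do in one-way sensitised isomerisations.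

Step 8
Reactants: 15 (E)-dienol ether
Product: 16 primary alcohol: (E)-dienol ether with free C1 hydroxymethyl on C10 (6S,9R,10S)
Conditions: iBu2AlH (2.5 equiv), CH2Cl2, −78 °C; aq. potassium sodium tartrate
Reagents that add atoms: none
Why: Reductive cleavage of the pivalate by the aluminium hydride; the silyl enol ether and silyl ether are inert to hydride, and the neutral tartrate work-up avoids hydrolysis of the dienol ether.

Step 9
Reactants: 16 primary alcohol
Product: 17 aldehyde: cyclopentane with the C1 formyl group on C10, the (1E)-3-methyl-1-(triethylsilyloxy)buta-1,3-dien-1-yl group on C6 (trans to formyl) and the triethylsilyloxy and isopropyl groups on C9 (6S,9R,10R)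
Conditions: SO3·pyridine, DMSO, iPr2NEt, CH2Cl2, 0 °C
Reagents that add atoms: none
Why: Parikh–Doering oxidation under basic, non-aqueous conditions stops at the aldehyde and leaves the acid-labile dienol ether intact; the hindered C10–H should not epimerise at 0 °C.

Step 10
Reactants: 17 aldehyde with (E)-dienol ether
Product: 18 (1S,6S,9R,10S)-1-hydroxy-3,6-dimethyl-9-(propan-2-yl)-9-(triethylsilyloxy)-trans-bicyclo[5.3.0]dec-3-en-5-one
Conditions: BF3·OEt2 (1.2 equiv), CH2Cl2 (0.005 M), −78 °C; aq. NaHCO3
Reagents that add atoms: none
Why: BF3 binds the C1 aldehyde oxygen and the 2-silyloxydiene attacks through its terminal carbon C2 in an open transition state, forming C1–C2; loss of silicon as the fluorosilane restores the C5 ketone conjugated to the new C3=C4 bond. The closest known reaction type is the vinylogous Mukaiyama aldol (γ-selective addition of silyl dienol ethers to Lewis-acid-activated aldehydes), here intramolecular. Ring A (C1, C2, C3, C4, C5, C6, C10) closes in a 7-exo-trig sense at the aldehyde carbon and is trans-fused because C5 and C1 already sit on opposite faces of ring B. The new stereocentre C1 is controlled by C10: in a chair-like transition state the aldehyde hydrogen is pseudo-axial and the BF3-bound oxygen pseudo-equatorial, pointing away from the ring and from the C9 silyl ether, which should give the (1S) carbinol with O cis to H-10. Attack through C4 would be a five-membered enolendo closure, which is stereoelectronically closed, and silyl dienol ethers are γ-selective in any case. Only the E dienol ether has C3 and C6 on the same side of C4=C5, and this geometry is secured in step 7; the rotamer that turns C2 toward C6 is also the less strained one, because it turns the C3 methyl away from the quaternary centre. High dilution favours ring closure over intermolecular aldol, and the base-free conditions at −78 °C keep C10 intact.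

Step 11
Reactants: 18 hydroxy enone; 19 4-methoxybenzoyl chloride
Product: 20 4-methoxybenzoate of 18 at C1 (1S,6S,9R,10S)
Conditions: pyridine, DMAP (cat.), CH2Cl2, 0 °C to rt
Reagents that add atoms: none
Why: DMAP-catalysed acylation of the only free hydroxyl, the equatorial C1 alcohol; the weakly basic conditions avoid vinylogous retro-aldol or elimination of the δ-oxygenated enone.

Step 12
Reactants: 20 C1 4-methoxybenzoate enone
Product: 21 (5S)-allylic alcohol: C5 hydroxyl cis to the C6 methyl (1S,5S,6S,9R,10S)
Conditions: NaBH4, CeCl3·7H2O, MeOH/CH2Cl2, −78 °C
Reagents that add atoms: none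
Why: Luche 1,2-reduction; hydride should attack the C5 carbonyl from the face opposite the axial C6 methyl, giving the equatorial (5S) alcohol, while the ester and silyl ether are untouched at −78 °C.

Step 13
Reactants: 21 (5S)-allylic alcohol
Product: 22 C5 acetate, C1 4-methoxybenzoate, C9 triethylsilyl ether (1S,5S,6S,9R,10S)
Conditions: Ac2O, pyridine, DMAP (cat.), CH2Cl2, 0 °C to rt
Reagents that add atoms: acetic anhydride, CC(=O)OC(C)=O
Why: DMAP-catalysed acetylation of the only free hydroxyl under non-ionising conditions, so the allylic C5 centre keeps its configuration.

Step 14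
Reactants: 22 silyl-protected diester
Product: 23 (1S,5S,6S,9R,10S)-5-acetoxy-9-hydroxy-3,6-dimethyl-9-(propan-2-yl)-trans-bicyclo[5.3.0]dec-3-en-1-yl 4-methoxybenzoate (target)
Conditions: HF·pyridine, pyridine, THF, 0 °C to rt
Reagents that add atoms: none
Why: Fluoride cleavage of the tertiary triethylsilyl ether under buffered, non-basic conditions, so that neither ester migrates or hydrolyses and the allylic acetate does not ionise.

## Compound list

1 | 2-methylpent-4-yn-2-ol | C#CCC(C)(C)O | starting material
2 | triethyl[(2-methylpent-4-yn-2-yl)oxy]silane | C#CCC(C)(C)O[Si](CC)(CC)CC | intermediate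
3 | 3-methylcyclopent-2-en-1-one | CC1=CC(=O)CC1 | starting material
4 | [4-methyl-4-(triethylsilyloxy)pent-1-en-2-yl]bis(2-methylpropyl)alane | C=C(CC(C)(C)O[Si](CC)(CC)CC)[Al](CC(C)C)CC(C)C | intermediate
5 | bis(2-methylpropyl)aluminium enolate (C9–O–Al, C9=C10) of the (S)-configured conjugate adduct | C=C(CC(C)(C)O[Si](CC)(CC)CC)[C@@]1(C)CCC(O[Al](CC(C)C)CC(C)C)=C1 | intermediate
6 | (2S,3S)-2-(hydroxymethyl)-3-methyl-3-[4-methyl-4-(triethylsilyloxy)pent-1-en-2-yl]cyclopentan-1-one | C=C(CC(C)(C)O[Si](CC)(CC)CC)[C@@]1(C)CCC(=O)[C@@H]1CO | intermediate
7 | isopropylmagnesium chloride | CC(C)[Mg]Cl | starting material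
8 | (1R,2S,3S)-2-(hydroxymethyl)-3-methyl-3-[4-methyl-4-(triethylsilyloxy)pent-1-en-2-yl]-1-(propan-2-yl)cyclopentan-1-ol | C=C(CC(C)(C)O[Si](CC)(CC)CC)[C@@]1(C)CC[C@@](O)(C(C)C)[C@@H]1CO | intermediate
9 | primary pivalate of 8 (6S,9R,10S) | C=C(CC(C)(C)O[Si](CC)(CC)CC)[C@@]1(C)CC[C@@](O)(C(C)C)[C@@H]1COC(=O)C(C)(C)C | intermediate
10 | ozonide (1,2,4-trioxolane at C5) of 9 | C1(CC(C)(C)O[Si](CC)(CC)CC)(OOCO1)[C@@]2(C)CC[C@@](O)(C(C)C)[C@@H]2COC(=O)C(C)(C)C | intermediate
11 | β-silyloxy ketone: C6 bears a 3-methyl-3-(triethylsilyloxy)butanoyl group (6S,9R,10S) | CC(C)(CC(=O)[C@@]1(C)CC[C@@](O)(C(C)C)[C@@H]1COC(=O)C(C)(C)C)O[Si](CC)(CC)CC | intermediate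
12 | enone: C6 bears a 3-methylbut-2-enoyl group; C9 free carbinol; C10 pivaloyloxymethyl (6S,9R,10S) | CC(C)=CC(=O)[C@@]1(C)CC[C@@](O)(C(C)C)[C@@H]1COC(=O)C(C)(C)C | intermediate
13 | C9 triethylsilyl ether of 12 | CC(C)=CC(=O)[C@@]1(C)CC[C@@](O[Si](CC)(CC)CC)(C(C)C)[C@@H]1COC(=O)C(C)(C)C | intermediate
14 | (Z)-dienol triethylsilyl ether (O cis to C3), C9 triethylsilyl ether, C1 pivalate | C=C(C)/C=C(\O[Si](CC)(CC)CC)[C@@]1(C)CC[C@@](O[Si](CC)(CC)CC)(C(C)C)[C@@H]1COC(=O)C(C)(C)C | intermediate
15 | (E)-dienol triethylsilyl ether (C3 cis to C6), C9 triethylsilyl ether, C1 pivalate | C=C(C)/C=C(/O[Si](CC)(CC)CC)[C@@]1(C)CC[C@@](O[Si](CC)(CC)CC)(C(C)C)[C@@H]1COC(=O)C(C)(C)C | intermediate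
16 | (E)-dienol ether primary alcohol (6S,9R,10S) | C=C(C)/C=C(/O[Si](CC)(CC)CC)[C@@]1(C)CC[C@@](O[Si](CC)(CC)CC)(C(C)C)[C@@H]1CO | intermediate
17 | (E)-dienol ether aldehyde, key-step precursor (6S,9R,10R) | C=C(C)/C=C(/O[Si](CC)(CC)CC)[C@@]1(C)CC[C@@](O[Si](CC)(CC)CC)(C(C)C)[C@@H]1C=O | intermediate
18 | (1S,6S,9R,10S)-1-hydroxy-3,6-dimethyl-9-(propan-2-yl)-9-(triethylsilyloxy)-trans-bicyclo[5.3.0]dec-3-en-5-one | O[C@H]1CC(C)=CC(=O)[C@@]2(C)CC[C@@](O[Si](CC)(CC)CC)(C(C)C)[C@H]12 | intermediate
19 | 4-methoxybenzoyl chloride | COc1ccc(C(=O)Cl)cc1 | starting material
20 | C1 4-methoxybenzoate of 18 | COc1ccc(C(=O)O[C@H]2CC(C)=CC(=O)[C@@]3(C)CC[C@@](O[Si](CC)(CC)CC)(C(C)C)[C@H]23)cc1 | intermediate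
21 | (5S)-allylic alcohol | COc1ccc(C(=O)O[C@H]2CC(C)=C[C@H](O)[C@@]3(C)CC[C@@](O[Si](CC)(CC)CC)(C(C)C)[C@H]23)cc1 | intermediate
22 | C5 acetate, C9 triethylsilyl ether | COc1ccc(C(=O)O[C@H]2CC(C)=C[C@H](OC(C)=O)[C@@]3(C)CC[C@@](O[Si](CC)(CC)CC)(C(C)C)[C@H]23)cc1 | intermediate
23 | (1S,5S,6S,9R,10S)-5-acetoxy-9-hydroxy-3,6-dimethyl-9-(propan-2-yl)-trans-bicyclo[5.3.0]dec-3-en-1-yl 4-methoxybenzoate | COc1ccc(C(=O)O[C@H]2CC(C)=C[C@H](OC(C)=O)[C@@]3(C)CC[C@@](O)(C(C)C)[C@H]23)cc1 | target

## Step count and least certain steps

Total: 14 steps. Longest linear sequence: 14 steps (from 1; 3, 7 and 19 enter at steps 2, 3 and 11).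

**Step 10 (key step).** The most likely failure is loss of the enol silyl group, or its transfer to the aldehyde oxygen, without C–C bond formation. The E dienol ether is twisted, and its γ-carbon only becomes nucleophilic once the diene flattens in the ring-shaped transition state. Ionisation of the tertiary C9 silyl ether by the Lewis acid is a second concern. Fallback: leave the Lewis-acid manifold. Treatment of 17 with anhydrous fluoride (tetrabutylammonium difluorotriphenylsilicate, THF, −78 to −20 °C) would release the ammonium dienolate, which adds to the unactivated aldehyde through C2, attack through C4 remaining geometrically closed. This sets out from 17 and comes back at 18 without a new compound.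

**Step 7.** The photostationary mixture may be insufficiently enriched in the E isomer, or the triplet diene may be lost to dimerisation, because the energy gap between the planar and twisted isomers is only estimated. Fallback: give up the preformed dienol ether geometry. Setting out from 12, selective silylation (Et3SiOTf, 2,6-lutidine, −78 °C) gives 13, now isolated. An excess of iBu2AlH reduces both the pivalate and the ketone to the allylic/primary diol F1. Dess–Martin periodinane oxidises both hydroxyls to the enone aldehyde F2. A substoichiometric alkoxide (KOtBu, tBuOH/THF, 0 °C) then forms the dienolate reversibly, so both geometries interconvert by proton transfer and the one that can reach C1 closes ring A. The sequence comes back at 18.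

**Step 2.** Control may be lost in the capture of the aluminium enolate: over-addition of formaldehyde, proton transfer that scrambles the enolate, or weak facial discrimination at C10. The aluminium enolate is a sluggish nucleophile and formaldehyde an unselective electrophile. Fallback: separate the two events. Setting out from 2 and 3, the same conjugate addition is run and enolate 5 is silylated with Me3SiOTf to the trimethylsilyl enol ether F3, which is isolated. Hydroxymethylation by a Lewis-acid-catalysed Mukaiyama aldol with aqueous formaldehyde (Yb(OTf)3, THF/H2O) then comes back at 6.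

**Step 3.** Enolisation toward C8 or β-hydride transfer from the branched reagent may outrun addition to the hindered ketone, and the bulky C6 substituent on the attacking face may erode selectivity. Fallback: setting out from 6, the smaller prop-1-en-2-ylmagnesium bromide with CeCl3 gives the isopropenyl carbinol F4. Pivaloylation of the primary alcohol gives the pivalate F5. Hydroxyl-directed hydrogenation with [Ir(cod)(PCy3)(py)]PF6 and H2 saturates the allylic-alcohol alkene in preference to the undirected, hindered alkene on C6 and comes back at 9.

**Step 12.** Hydride may be delivered from the methyl face, or 1,4-reduction may compete, if ring A adopts a conformation in which the C6 methyl is not axial. Fallback: the C5-epimeric allylic alcohol F6 is inverted and acetylated in one operation by a Mitsunobu reaction with acetic acid (PPh3, diisopropyl azodicarboxylate, THF), setting out from 20 and coming back at 22.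

## Further compounds

F0 | step 10 | none | none
F1 | step 7 | allylic/primary diol from reduction of 13 (C5 epimers) | CC(C)=CC(O)[C@@]1(C)CC[C@@](O[Si](CC)(CC)CC)(C(C)C)[C@@H]1CO
F2 | step 7 | enone aldehyde with C9 triethylsilyl ether | CC(C)=CC(=O)[C@@]1(C)CC[C@@](O[Si](CC)(CC)CC)(C(C)C)[C@@H]1C=O
F3 | step 2 | trimethylsilyl enol ether of the (S)-configured conjugate adduct | C=C(CC(C)(C)O[Si](CC)(CC)CC)[C@@]1(C)CCC(O[Si](C)(C)C)=C1
F4 | step 3 | isopropenyl carbinol analogue of 8 | C=C(CC(C)(C)O[Si](CC)(CC)CC)[C@@]1(C)CC[C@@](O)(C(C)=C)[C@@H]1CO
F5 | step 3 | primary pivalate of F4 | C=C(CC(C)(C)O[Si](CC)(CC)CC)[C@@]1(C)CC[C@@](O)(C(C)=C)[C@@H]1COC(=O)C(C)(C)C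
F6 | step 12 | (5R)-allylic alcohol, C5 epimer of 21 | COc1ccc(C(=O)O[C@H]2CC(C)=C[C@@H](O)[C@@]3(C)CC[C@@](O[Si](CC)(CC)CC)(C(C)C)[C@H]23)cc1
A1 | alternative 1 | aldol adduct with C6, C10 and C1 set | O[C@@H](C/C(C)=C\I)[C@H]1C(=O)CC[C@]1(C)C(OC)OC
A2 | alternative 1 | 3-(dimethoxymethyl)cyclopent-2-en-1-one | COC(OC)C1=CC(=O)CC1
A3 | alternative 1 | (Z)-4-iodo-3-methylbut-3-enal | O=CC/C(C)=C\I
A4 | alternative 2 | methyl cyclopentanecarboxylate from ring contraction | COC(=O)[C@H]1[C@H](C(C)=C)CC[C@]1(C)COCc1ccccc1
A5 | alternative 2 | 2-diazo ketone precursor | C=C(C)[C@@H]1CC[C@](C)(COCc2ccccc2)C(=O)C1=[N+]=[N-]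
A6 | alternative 3 | 3-methylenecycloheptane-1,5-dione | O=C1CC(=C)CC(=O)[C@@](C)(CCC2(C(C)C)OCCO2)C1
A7 | alternative 3 | 4,4-disubstituted cyclopentane-1,3-dione | O=C1CC(=O)[C@@](C)(CCC2(C(C)C)OCCO2)C1
A8 | alternative 3 | propa-1,2-diene | C=C=C
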